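in all of them: substrate 0.095 M; first nucleophile 0.105 M
- green: second nucleophile 0.17 M (fed, over 10 h); temperature 35 °C; run made earlier; the fed solution adds 0.20 times the starting volume
- red: second nucleophile 0.27 M (fed, over 10 h); temperature 50 °C; run made earlier; the fed solution adds 0.20 times the starting volume
- theta: second nucleophile 0.124 M; temperature 50 °C; everything together at the start, the whole solution of second nucleophile included, so that from the start the volume is larger by 0.20 times the starting volume; time 10 h
- delta: second nucleophile 0.124 M (fed, over 10 h); temperature 50 °C; the fed solution adds 0.20 times the starting volume; time 10 h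

| green: time / h | green: target / % | red: time / h | red: target / % |
|---|---|---|---|
| 2.00 | 4.9 | 1.00 | 23.4 |
| 4.00 | 6.7 | 2.00 | 31.2 |
| 6.00 | 7.3 | 3.00 | 30.6 |
| 12.0 | 7.0 | 6.00 | 24.6 |
| 25.0 | 6.2 | 12.0 | 17.2 |

(standard deviation of a reading: 0.3 percentage points)

- amounts are per litre of the starting volume; all of the dose is in the solution fed
- the earlier runs were read with a standard deviation of 0.3 percentage points

- which one finishes higher in amount of target, in percent of the substrate charged ("neither" within 2 percentage points) (theta / delta / neither)
- amount of target at the end, in percent of the substrate charged, theta
- amount of target at the end, in percent of the substrate charged, delta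

1. Amounts. Substrate is charged at less than either nucleophile, so it is the limiting reagent, and I ask how its charge splits between second nucleophile and target.

2. Temperature. Heat speeds substrate's loss, so I read that loss at the asked temperature. In red after 1.00 h, I count target plus fed second nucleophile, one substrate each, as the fraction gone. Taken as first order, that gives a rate constant of 0.730 h⁻¹.

3. Feed. I define the feed ratio 0.179: the feed, as a fraction of the substrate charge per hour, over the fraction substrate first loses per hour. A longer feed lowers it. For delta, I let the feed capture substrate until substrate's loss falls to the feed rate, at 2.36 h. Then the remainder, a fraction equal to the ratio, is captured too. The captured share is the ratio times (1 + ln(1/ratio)), or 48.7%, which leaves 51.3% for target.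

4. Time. Late in red, target falls at 0.0596 h⁻¹. Dating delta's target at 2.36 h, I expect 32.6% at the end.

5. Dosing. In theta the dose is there at the start, covering 1.31 times the substrate charge, so I expect target below green's peak reading of 7.3%, and delta ahead.

6. The forecast gives delta, with 1% for theta, "limited by the unknown fast rate", and 25% for delta.

7. The flask gives delta: 29.8% for delta against 3.06% for theta.

    substrate → intermediate (k = 0.910 h⁻¹, Ea = 95.0 kJ mol⁻¹)
    target → over-reaction product (k = 0.00800 h⁻¹, Ea = 104 kJ mol⁻¹)
    first nucleophile + intermediate → target (k = 23.0 M⁻¹ h⁻¹, Ea = 74.0 kJ mol⁻¹)
    second nucleophile + intermediate → other capture product (k = 560 M⁻¹ h⁻¹, Ea = 41.0 kJ mol⁻¹)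
    intermediate → side product (k = 0.110 h⁻¹, Ea = 95.0 kJ mol⁻¹)
    target ⇌ isomer of the product (K = 2.00, k = 0.0790 h⁻¹, Ea = 103 kJ mol⁻¹, ΔH = −72.0 kJ mol⁻¹)
    (constants at 50 °C)

Delta ends with other capture product at 40.0%, against my captured share of 48.7%. For delta run at 35 °C, the 20% of substrate left after 10 h, taken as first order, gives a rate constant of 0.163 h⁻¹. The feed ratio is then higher than in delta at 0.802, and the captured share is 97.9%, or 77.9% once the substrate still there is taken off. That flask consumes 80.0% of its substrate and holds 67.6% as other capture product. Its target ends at 11.0%.

The earlier runs and the new flask are simulated for an exercise, noise included.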